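The earlier runs and the new flask come from a simulation with made-up constants; noise was put on by code.

the same everywhere: left-handed substrate 0.20 M; right-handed substrate 0.20 M
- grey: reagent 0.80 M; free catalyst 37 mM; racemization catalyst 9 mM; run made earlier
- green: reagent 0.80 M; free catalyst 64 mM; racemization catalyst 9 mM; run made earlier
- autumn: reagent 0.800 M; free catalyst 25 mM; racemization catalyst 9.0 mM; time 40 min
- midnight: reagent 0.800 M; free catalyst 40 mM; racemization catalyst 9.0 mM; time 40 min
- dawn: reagent 0.800 M; free catalyst 50 mM; racemization catalyst 9.0 mM; time 40 min

| run | time / min | left-handed product / % | right-handed product / % | left-handed substrate / % |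
|---|---|---|---|---|
| grey | 2.50 | 8 | 0 | 41 |
| grey | 8.00 | 21 | 0 | 27 |
| grey | 12.0 | 25 | 3 | 24 |
| grey | 20.0 | 34 | 3 | 12 |
| green | 2.50 | 13 | 2 | 35 |
| green | 8.00 | 29 | 2 | 20 |
| green | 12.0 | 37 | 1 | 13 |
| green | 20.0 | 44 | 2 | 4 |

(readings scatter by 1.5 percentage points)

- share of left-handed product in all that became left-handed product or right-handed product for autumn, midnight, dawn, in this order
- how that number moves from the first to the last of them (rises all the way / falls, then rises / rises, then falls / hardly changes / falls all the way)

- free catalyst is single-handed; left-handed substrate and right-handed substrate are mirror images of each other, charged as a racemate, each of them at the stated concentration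
- "hardly changes" means that all values lie within two and a half points (for a concentration: within two and a half percent of the largest)

The constants of the two mirror-image reactions reach the share as one ratio, provided free catalyst and reagent act on both substrates alike: the selectivity factor s, the logarithm of the fraction of left-handed substrate left over the logarithm of the fraction of right-handed substrate left. Each substrate's charge is half of the percent scale, and the last rows of the grey and green runs, both at 20.0 min, pooled, give s = 38.5, a rough reading, since right-handed product stands there at 3% and 2% against a scatter of 1.5 percentage points.

How does the comparison of rates drift? At the start right-handed product forms at 2.60% of the rate of left-handed product, but that figure grows as left-handed substrate thins: in the green run at 20.0 min, with a fraction of 8.00% left, it is 32.5%.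

How far, then, does each flask get? If equal products of catalyst and time remove equal fractions, the grey run's reading predicts that autumn keeps 14.5% of its left-handed substrate and dawn 2.11%. With s, this reckoning gives shares of 94.6% for autumn and 91.1% for dawn, a drop of 3.5 points, beyond the margin of "hardly changes".

The forecast, holding that “it is proportional to catalyst”, gives 94.6%, 92.5% and 91.1%, so that the share falls all the way.

The flask gives 95.4%, 93.9% and 92.9%, so that the share hardly changes.

    reagent + free catalyst + right-handed substrate → free catalyst + right-handed product (k = 0.0600 M⁻² min⁻¹)
    reagent + racemization catalyst → spent catalyst (k = 2.42 M⁻¹ min⁻¹)
    reagent + free catalyst + left-handed substrate → free catalyst + left-handed product (k = 2.57 M⁻² min⁻¹)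
    left-handed substrate + racemization catalyst ⇌ right-handed substrate + racemization catalyst, rate k4*[racemization catalyst]*[left-handed substrate] forward; the back reaction follows from the equilibrium constant (k = 9.52 M⁻¹ min⁻¹)

At 40.0 min dawn keeps 3.8% of its left-handed substrate, more than the reckoned 2.11%. The largest single effect on dawn's share is the time given: at ten times as long the share is 67.8% against 92.9%, with left-handed substrate at 0% and right-handed product at 23.8%. Reagent enters both product rate laws to the same power, so s carries over to the simulated fractions: dawn's 3.8% gives a share of 92.2% against 92.9%, and autumn's 18% gives 95.0% against 95.4%.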